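Charge over solubility runs from 1.62 in teal to 4.05 in green, and your hunch is that target climbs with it, so here is my quick reckoning for these flasks.

| flask | solid substrate | time |
|---|---|---|
| teal | 0.12 M | 12 h |
| blue | 0.20 M | 12 h |
| green | 0.30 M | 12 h |

    starting material + 2 target → 3 target (k1 = 0.0060 M⁻² s⁻¹)
    starting material → target (k2 = 6.9 × 10⁻⁶ s⁻¹)
    solid substrate ⇌ starting material, rate k3*(cs3 - [starting material]) while solid is left; crystals form when [starting material] > cs3 (cs3 = 0.074 M, k3 = 2.9 × 10⁻⁴ s⁻¹)
    2 starting material → self-condensation product (k4 = 6.0 × 10⁻⁵ M⁻¹ s⁻¹)

1. [target] at the end for teal, blue, green, in this order
2. how that number moves from the first to the last of them (rises all the way / hardly changes / falls, then rises / falls all the way / rises, then falls)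

Dissolving has a characteristic time of 0.958 h, shorter than the 12 h run. So the solution soon stands below the solubility 0.074 M by a gap of 0.00403 M, the loss by the uncatalysed step and self-condensation divided by the dissolution coefficient. That puts the starting material at a level L of 0.0700 M, where dissolving replaces what the reactions take (a steady state, in the usual term). At L, those two steps take 0.00385 M h⁻¹.

Now I write the balance of the solid. What it must give up by the end is what stands in solution plus what has reacted, and, leaving the autocatalytic step aside for the moment, I call this the draw, D = L + loss × time, which is 0.116 M. D is smaller than every charge, by 0.00379 M in teal, so by this reckoning solid lasts through each run and the three solutions are alike.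

Target is then, by my estimate, the uncatalysed rate times the time, 0.0209 M in each flask. I keep that number because, even at that much target, the autocatalytic step's rate per unit of starting material, 0.00940 h⁻¹, is smaller than the uncatalysed 0.025 h⁻¹, though it is not nothing, so the estimate may come out a little low.

The forecast reads 0.021 M, 0.021 M, 0.021 M, shape hardly changes, since “solid remains in all three runs”.

The simulation gives 0.0218 M, 0.0218 M, 0.0218 M, shape hardly changes. In teal, dissolving leads at 1.37 h, making starting material 7.39 times as fast as it is used, and by 12.0 h that ratio is 0.973, with 4.88 % of the charge still solid and the uncatalysed step's half-life of 28 h shorter than the autocatalytic step's 68 h. Against the draw of 0.116 M, the solid has given up 0.114 M in teal and 0.114 M in green at 12.0 h.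

(The constants are made up; no experiment stands behind them.)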